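**Plan**

1. Carotenoid numbering is used: ring C1 = CMe2, C3 and C4 = carbinol carbons, C5(Me)=C6, chain from C6. The chain is cut at C7=C8 (Wittig) into a C10 ring phosphonium salt and the C30 aldehyde apo-8'-lycopenal, and at C7'=C8' (Wittig) into a geranyl phosphonium salt and the C20 dialdehyde crocetindial.
2. In the ring, the trans-3,4-diol comes from anti hydrolysis of a cis-3,4-epoxide. The epoxide and the carbocycle come from one [3+3] annulation that cuts C1–C6 and C3–C4.
3. Enabling feature: C4–C5(Me)=C6–C7(=O) is a 3-methylcrotonate whose C4 bears oxygen, so C4 can be a sulfonium-ylide carbon and C6 its vinylogous nucleophilic end. C1(Me2)–C2–C3(O) is 3-methylbut-2-enal, a 1,3-dielectrophile. C1 carries two identical methyl groups, so the most hindered bond needs no stereocontrol.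
4. Forward order: chiral sulfonium salt → ring and epoxide in one step → diol → bis-silyl ether → C10 phosphonium salt. Separately, geranyl salt + crocetindial → C30 aldehyde. Then Wittig union and desilylation.
5. Stereochemistry: C3 and C4 are set together in the epoxide-forming closure by the chiral sulfide (cis by the ring). Water then inverts C4 to give (3R,4R). Chain E-geometry comes from the Wittig reactions followed by iodine-catalysed equilibration.

Key step: step 2

Assumption: one enantiomer of the sulfide is taken to deliver the (1S,6R)-epoxide; both are commercial, and the one required is assigned by a test reaction. Commercial 1 may be an E/Z mixture, and both isomers should converge in step 2.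

**Step 1**
Reactants: 1 ethyl (E)-4-bromo-3-methylbut-2-enoate; 2 4,7,7-trimethyl-6-thiabicyclo[3.2.1]octane (isothiocineole), using the enantiomer that gives (1S,6R)-8 in step 2
Product: 3 6-[(2E)-4-ethoxy-2-methyl-4-oxobut-2-en-1-yl]-4,7,7-trimethyl-6-thiabicyclo[3.2.1]octan-6-ium tetrafluoroborate (alkyl group on the exo lone pair of sulfur)
Conditions: NaBF4 (aq.), CH2Cl2, rt
Reagents that add atoms: sodium tetrafluoroborate, [Na+].F[B-](F)(F)F
Why: SN2 S-alkylation of the sulfide by the primary allylic bromide on its exposed lone pair should give one sulfonium diastereomer, and exchange to the non-nucleophilic tetrafluoroborate prevents the reverse reaction (sulfonium salt formation).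

**Step 2**
Reactants: 3 sulfonium tetrafluoroborate; 4 3-methylbut-2-enal
Product: 8 ethyl (1S,6R)-2,4,4-trimethyl-7-oxabicyclo[4.1.0]hept-2-ene-3-carboxylate, via sulfonium ylide 5 (not isolated), via aldehyde-bearing ylide 6 (not isolated), via betaine 7 (not isolated)
Conditions: Cs2CO3 (1.5 equiv), 4 (2 equiv), DME, 0 °C → rt
Reagents that add atoms: none
Why: Proposed new method: Cs2CO3 turns 3 into the ester-conjugated allylic ylide 5, whose sulfur-remote carbon C6 adds 1,4 to the β,β-dimethyl terminus of 4 (C1–C6 bond, quaternary C1); a proton shift from C6 re-forms the sulfonium ylide 6 with C5=C6 conjugated to the ester, and the ylide carbon C4 then adds to the tethered aldehyde C3 (C3–C4 bond) to give betaine 7, whose alkoxide expels the sulfide. The closest known reaction type is the tandem Michael addition/ylide epoxidation of crotonate-derived sulfonium ylides with enones to cyclohexadiene epoxides (a sulfur-ylide formal [3+3] annulation ending in a Corey–Chaykovsky closure, also known with chiral sulfonium salts); new here are the β,β-disubstituted enal as acceptor and the 3-methyl group on the ylide, while conjugate addition of stabilised allylic carbanions to β,β-dimethyl acrylates is known. The carbocycle closes 6-exo-trig (ylide carbon onto C=O) and the oxirane 3-exo-tet (alkoxide displaces the sulfonium group with inversion at C4), so the epoxide can only be cis-fused. C1 is not a stereocentre, and the transient C6 centre and the E/Z geometry of 3 are erased in the proton shift, so the only stereocentres, C3 and C4, are set together in the closure: the relative configuration by the ring, the absolute configuration by the rigid bicyclic sulfonium group, which should leave one face of the ylide carbon open to the aldehyde. The step needs γ-1,4 attack to win over α-1,2 attack (direct epoxidation of the aldehyde) and α-1,4 attack (vinylcyclopropane): the bulky sulfonium group shields the α-carbon, betaine formation from an ester-stabilised ylide is reversible whereas the Michael/proton-shift/ring-closure channel ends irreversibly, and the mild heterogeneous base keeps the ylide concentration low.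

**Step 3**
Reactants: 8 epoxy ester
Product: 9 ethyl (3R,4R)-3,4-dihydroxy-2,6,6-trimethylcyclohex-1-ene-1-carboxylate
Conditions: HClO4 (5 mol %), THF/H2O 3:1, 0 °C → rt
Reagents that add atoms: water, O
Why: Acid-catalysed anti opening (Fürst–Plattner, SN2-type) of the γ,δ-epoxy enoate by water at the allylic carbon C4 should invert C4 and leave C3 untouched, giving the trans-diol; attack at C3 is non-allylic and meets a syn-axial methyl of C1.

**Step 4**
Reactants: 9 trans-diol ester
Product: 10 ethyl (3R,4R)-3,4-bis[(tert-butyldimethylsilyl)oxy]-2,6,6-trimethylcyclohex-1-ene-1-carboxylate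
Conditions: TBSOTf (2.5 equiv), 2,6-lutidine, CH2Cl2, −78 → 0 °C
Reagents that add atoms: tert-butyldimethylsilyl triflate, CC(C)(C)[Si](C)(C)OS(=O)(=O)C(F)(F)F
Why: Standard silylation of both secondary alcohols with the silyl triflate; the silyl ethers withstand hydride, ylide base and iodine and are removed at the end by fluoride without acid.

**Step 5**
Reactants: 10 bis-silyl ester
Product: 11 [(3R,4R)-3,4-bis[(tert-butyldimethylsilyl)oxy]-2,6,6-trimethylcyclohex-1-en-1-yl]methanol
Conditions: i-Bu2AlH (3 equiv), CH2Cl2, −78 → 0 °C; aq. KNaC4H4O6 work-up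
Reagents that add atoms: none
Why: 1,2-Reduction of the hindered conjugated ester to the allylic alcohol by two hydride transfers from the aluminium hydride, as for cyclogeranate esters; silyl ethers and stereocentres are untouched.

**Step 6**
Reactants: 11 allylic alcohol
Product: 13 {[(3R,4R)-3,4-bis[(tert-butyldimethylsilyl)oxy]-2,6,6-trimethylcyclohex-1-en-1-yl]methyl}triphenylphosphonium bromide, via allylic bromide 12 (not isolated)
Conditions: CBr4 (1.1 equiv), PPh3 (1.1 equiv), CH2Cl2, 0 °C; then PPh3 (1.2 equiv), MeCN, 40 °C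
Reagents that add atoms: carbon tetrabromide, BrC(Br)(Br)Br; triphenylphosphine, c1ccc(cc1)P(c1ccccc1)c1ccccc1
Why: Appel bromination of the primary allylic alcohol under neutral conditions (no acid that could ionise the allylic C4 silyl ether), then SN2 quaternisation of triphenylphosphine at the primary carbon.

**Step 7**
Reactants: 14 geranyl bromide
Product: 15 [(2E)-3,7-dimethylocta-2,6-dien-1-yl]triphenylphosphonium bromide
Conditions: PPh3, toluene, rt
Reagents that add atoms: triphenylphosphine, c1ccc(cc1)P(c1ccccc1)c1ccccc1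
Why: SN2 quaternisation of triphenylphosphine by the primary allylic bromide, the salt precipitating from toluene.

**Step 8**
Reactants: 15 geranyl phosphonium bromide; 16 crocetindial (all-E 2,6,11,15-tetramethylhexadeca-2,4,6,8,10,12,14-heptaenedial)
Product: 18 all-E 2,6,11,15,19,23-hexamethyltetracosa-2,4,6,8,10,12,14,16,18,22-decaenal (apo-8'-lycopenal), via geranylidene phosphorane 17 (not isolated)
Conditions: n-BuLi, THF, −78 → 0 °C; ylide added slowly to 16 (2.5 equiv), THF/CH2Cl2, −78 °C → rt; then I2 (2 mol %), heptane, daylight, rt; crystallisation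
Reagents that add atoms: none
Why: Wittig olefination forms C7'=C8'; inverse addition to excess dialdehyde should favour mono-condensation (the excess is recovered), and iodine-catalysed equilibration should turn the E/Z mixture into the all-E aldehyde.

**Step 9**
Reactants: 13 ring phosphonium bromide; 18 C30 aldehyde
Product: 20 (3R,4R)-3,4-bis[(tert-butyldimethylsilyl)oxy]-β,ψ-carotene (all-E), via ring ylide 19 (not isolated)
Conditions: n-BuLi, THF, −78 °C; 18, −78 °C → rt; then I2 (2 mol %), heptane, daylight, rt
Reagents that add atoms: none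
Why: Wittig olefination of the polyenal with the allylic ylide forms C7=C8, a standard end-group-to-chain union in carotenoid chemistry; the 7Z isomer is strained against the ring methyl groups, so iodine equilibration should give all-E, and the stereocentres are not involved.

**Step 10**
Reactants: 20 bis-silyl carotenoid
Product: 21 (3R,4R)-β,ψ-carotene-3,4-diol (all-E), the target
Conditions: Bu4NF (4 equiv), AcOH (4 equiv), THF, 0 °C → rt, dark, argon
Reagents that add atoms: none
Why: Fluoride cleaves both Si–O bonds; buffering with acetic acid keeps the medium near neutral, so the polyene and the allylic C4 alcohol should survive.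

**Compound list**

1 | ethyl (E)-4-bromo-3-methylbut-2-enoate | CCOC(=O)/C=C(\C)CBr | starting material
2 | 4,7,7-trimethyl-6-thiabicyclo[3.2.1]octane (isothiocineole; one enantiomer, its stereocentres left unspecified in the SMILES of 2, 3 and 5–7) | CC1CCC2CC1SC2(C)C | starting material
3 | 6-[(2E)-4-ethoxy-2-methyl-4-oxobut-2-en-1-yl]-4,7,7-trimethyl-6-thiabicyclo[3.2.1]octan-6-ium tetrafluoroborate, alkyl group exo on sulfur | CC1CCC2CC1[S+](C/C(C)=C/C(=O)OCC)C2(C)C.F[B-](F)(F)F | intermediate
4 | 3-methylbut-2-enal | CC(C)=CC=O | starting material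
5 | sulfonium ylide of 3 (carbanion on the sulfur-bound CH) | CC1CCC2CC1[S+]([CH-]/C(C)=C/C(=O)OCC)C2(C)C | intermediate
6 | sulfonium ylide carrying a 2-methyl-4-oxobutan-2-yl group on the ester-bearing alkene carbon (ylide carbon and quaternary carbon cis) | CC1CCC2CC1[S+]([CH-]/C(C)=C(/C(=O)OCC)C(C)(C)CC=O)C2(C)C | intermediate
7 | betaine: cyclohexene with the sulfonium group on C4 and the alkoxide on C3, trans | CC1CCC2CC1[S+]([C@@H]3C(C)=C(C(=O)OCC)C(C)(C)C[C@H]3[O-])C2(C)C | intermediate
8 | ethyl (1S,6R)-2,4,4-trimethyl-7-oxabicyclo[4.1.0]hept-2-ene-3-carboxylate | CCOC(=O)C1=C(C)[C@@H]2O[C@@H]2CC1(C)C | intermediate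
9 | ethyl (3R,4R)-3,4-dihydroxy-2,6,6-trimethylcyclohex-1-ene-1-carboxylate | CCOC(=O)C1=C(C)[C@@H](O)[C@H](O)CC1(C)C | intermediate
10 | ethyl (3R,4R)-3,4-bis[(tert-butyldimethylsilyl)oxy]-2,6,6-trimethylcyclohex-1-ene-1-carboxylate | CCOC(=O)C1=C(C)[C@@H](O[Si](C)(C)C(C)(C)C)[C@H](O[Si](C)(C)C(C)(C)C)CC1(C)C | intermediate
11 | [(3R,4R)-3,4-bis[(tert-butyldimethylsilyl)oxy]-2,6,6-trimethylcyclohex-1-en-1-yl]methanol | OCC1=C(C)[C@@H](O[Si](C)(C)C(C)(C)C)[C@H](O[Si](C)(C)C(C)(C)C)CC1(C)C | intermediate
12 | (3R,4R)-1-(bromomethyl)-3,4-bis[(tert-butyldimethylsilyl)oxy]-2,6,6-trimethylcyclohex-1-ene | BrCC1=C(C)[C@@H](O[Si](C)(C)C(C)(C)C)[C@H](O[Si](C)(C)C(C)(C)C)CC1(C)C | intermediate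
13 | {[(3R,4R)-3,4-bis[(tert-butyldimethylsilyl)oxy]-2,6,6-trimethylcyclohex-1-en-1-yl]methyl}triphenylphosphonium bromide | [Br-].c1ccccc1[P+](c1ccccc1)(c1ccccc1)CC1=C(C)[C@@H](O[Si](C)(C)C(C)(C)C)[C@H](O[Si](C)(C)C(C)(C)C)CC1(C)C | intermediate
14 | geranyl bromide, (2E)-1-bromo-3,7-dimethylocta-2,6-diene | CC(C)=CCC/C(C)=C/CBr | starting material
15 | [(2E)-3,7-dimethylocta-2,6-dien-1-yl]triphenylphosphonium bromide | CC(C)=CCC/C(C)=C/C[P+](c1ccccc1)(c1ccccc1)c1ccccc1.[Br-] | intermediate
16 | crocetindial, (2E,4E,6E,8E,10E,12E,14E)-2,6,11,15-tetramethylhexadeca-2,4,6,8,10,12,14-heptaenedial | O=C/C(C)=C/C=C/C(C)=C/C=C/C=C(C)/C=C/C=C(C)/C=O | starting material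
17 | geranylidene triphenylphosphorane | CC(C)=CCC/C(C)=C/C=P(c1ccccc1)(c1ccccc1)c1ccccc1 | intermediate
18 | apo-8'-lycopenal, (2E,4E,6E,8E,10E,12E,14E,16E,18E)-2,6,11,15,19,23-hexamethyltetracosa-2,4,6,8,10,12,14,16,18,22-decaenal | CC(C)=CCC/C(C)=C/C=C/C(C)=C/C=C/C(C)=C/C=C/C=C(C)/C=C/C=C(C)/C=O | intermediate
19 | {[(3R,4R)-3,4-bis[(tert-butyldimethylsilyl)oxy]-2,6,6-trimethylcyclohex-1-en-1-yl]methylidene}triphenylphosphorane | c1ccccc1P(c1ccccc1)(c1ccccc1)=CC1=C(C)[C@@H](O[Si](C)(C)C(C)(C)C)[C@H](O[Si](C)(C)C(C)(C)C)CC1(C)C | intermediate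
20 | (3R,4R)-3,4-bis[(tert-butyldimethylsilyl)oxy]-β,ψ-carotene, all-E | CC(C)=CCC/C(C)=C/C=C/C(C)=C/C=C/C(C)=C/C=C/C=C(C)/C=C/C=C(C)/C=C/C1=C(C)[C@@H](O[Si](C)(C)C(C)(C)C)[C@H](O[Si](C)(C)C(C)(C)C)CC1(C)C | intermediate
21 | (3R,4R)-β,ψ-carotene-3,4-diol, all-E | CC(C)=CCC/C(C)=C/C=C/C(C)=C/C=C/C(C)=C/C=C/C=C(C)/C=C/C=C(C)/C=C/C1=C(C)[C@@H](O)[C@H](O)CC1(C)C | target

**Step count and risks**

Total step count: 10. Longest linear sequence: 8 steps (steps 1–6, 9, 10).

Steps most likely to fail:

Step 2 (proposed new method). Conjugate addition at the β,β-dimethyl carbon may be too slow, so that the ylide adds 1,2 to the aldehyde and closes to an acyclic vinyl epoxide, or closes a cyclopropane after α-attack. The fallback sets out from 1 and 4, forms the two bonds one after the other by known reactions, and comes back at 8. Heating 1 with triethyl phosphite (Arbuzov reaction) gives ethyl (E)-4-(diethoxyphosphoryl)-3-methylbut-2-enoate F1. Horner–Wadsworth–Emmons reaction of F1 with 4 (NaH, THF, 0 °C) forms the C3–C4 bond as an alkene in ethyl (2E,4E)-3,7-dimethylocta-2,4,6-trienoate F2. Irradiation (350 nm) equilibrates the central double bond, and heating (toluene, sealed tube, 140 °C) drives disrotatory 6π-electrocyclisation of the 4Z isomer, which forms the C1–C6 bond in racemic ethyl 2,6,6-trimethylcyclohexa-2,4-diene-1-carboxylate F3. DBU moves the diene into conjugation to give ethyl 2,6,6-trimethylcyclohexa-1,3-diene-1-carboxylate (ethyl safranate) F4, an ester that is also sold as a perfumery chemical. Jacobsen–Katsuki epoxidation of its cis-disubstituted 3,4-double bond ([N,N'-bis(3,5-di-tert-butylsalicylidene)-1,2-cyclohexanediaminato]manganese chloride of trivalent manganese, NaOCl, 4-phenylpyridine N-oxide, CH2Cl2, 0 °C; catalyst enantiomer chosen for the (1S,6R) product) then gives 8.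

Step 3. Water may also attack the non-allylic carbon, each such event giving the enantiomeric trans-diol and so eroding the enantiomeric purity, or partial ionisation at C4 may give some cis-diol. The fallback sets out from 8 and comes back at 9; it fixes the regiochemistry through a π-allyl intermediate and then corrects C4. Opening of 8 with Pd(PPh3)4 (zerovalent palladium, 5 mol %) and B(OH)3 in THF, a known opening of γ,δ-epoxy enoates with net retention in which oxygen can only be delivered to the free allyl terminus C4, gives ethyl (3S,4R)-3,4-dihydroxy-2,6,6-trimethylcyclohex-1-ene-1-carboxylate F5. MnO2 (CH2Cl2, rt) oxidises only the allylic hydroxyl to give ethyl (4R)-4-hydroxy-2,6,6-trimethyl-3-oxocyclohex-1-ene-1-carboxylate F6. Hydroxyl-directed reduction with Me4NBH(OAc)3 (MeCN/AcOH, −20 °C) delivers hydride on the face of the remaining hydroxyl and should give the trans-diol 9.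

Step 9. Ylide formation and condensation at the carbon flanked by the quaternary centre and the substituted alkene may be sluggish, and the ylide may lose silanolate from C4 by vinylogous elimination. The fallback reverses the polarity of the union; it sets out from 11 and 18 and comes back at 20. MnO2 (CH2Cl2, rt) oxidises 11 to (3R,4R)-3,4-bis[(tert-butyldimethylsilyl)oxy]-2,6,6-trimethylcyclohex-1-ene-1-carbaldehyde F7. NaBH4 (EtOH/THF, 0 °C) reduces 18 to all-E 2,6,11,15,19,23-hexamethyltetracosa-2,4,6,8,10,12,14,16,18,22-decaen-1-ol F8, which with PPh3·HBr (MeOH/CH2Cl2, rt) gives the corresponding (polyenyl)triphenylphosphonium bromide F9. Wittig reaction of the stabilised ylide of F9 (NaOMe, CH2Cl2/MeOH, 0 °C → rt) with F7, followed by iodine equilibration, gives 20.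

**Further compounds**

F1 | step 2 | ethyl (E)-4-(diethoxyphosphoryl)-3-methylbut-2-enoate | CCOC(=O)/C=C(\C)CP(=O)(OCC)OCC
F2 | step 2 | ethyl (2E,4E)-3,7-dimethylocta-2,4,6-trienoate | CCOC(=O)/C=C(C)/C=C/C=C(C)C
F3 | step 2 | ethyl 2,6,6-trimethylcyclohexa-2,4-diene-1-carboxylate (racemic) | CCOC(=O)C1C(C)=CC=CC1(C)C
F4 | step 2 | ethyl 2,6,6-trimethylcyclohexa-1,3-diene-1-carboxylate (ethyl safranate) | CCOC(=O)C1=C(C)C=CCC1(C)C
F5 | step 3 | ethyl (3S,4R)-3,4-dihydroxy-2,6,6-trimethylcyclohex-1-ene-1-carboxylate | CCOC(=O)C1=C(C)[C@H](O)[C@H](O)CC1(C)C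
F6 | step 3 | ethyl (4R)-4-hydroxy-2,6,6-trimethyl-3-oxocyclohex-1-ene-1-carboxylate | CCOC(=O)C1=C(C)C(=O)[C@H](O)CC1(C)C
F7 | step 9 | (3R,4R)-3,4-bis[(tert-butyldimethylsilyl)oxy]-2,6,6-trimethylcyclohex-1-ene-1-carbaldehyde | O=CC1=C(C)[C@@H](O[Si](C)(C)C(C)(C)C)[C@H](O[Si](C)(C)C(C)(C)C)CC1(C)C
F8 | step 9 | all-E 2,6,11,15,19,23-hexamethyltetracosa-2,4,6,8,10,12,14,16,18,22-decaen-1-ol | CC(C)=CCC/C(C)=C/C=C/C(C)=C/C=C/C(C)=C/C=C/C=C(C)/C=C/C=C(C)/CO
F9 | step 9 | [all-E 2,6,11,15,19,23-hexamethyltetracosa-2,4,6,8,10,12,14,16,18,22-decaen-1-yl]triphenylphosphonium bromide | CC(C)=CCC/C(C)=C/C=C/C(C)=C/C=C/C(C)=C/C=C/C=C(C)/C=C/C=C(C)/C[P+](c1ccccc1)(c1ccccc1)c1ccccc1.[Br-]
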